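Compare two readings. Starting material reacts with partner in a closed, stirred, isothermal flask. First product and bis adduct are read; the other mono adduct is not.

all flasks: starting material 0.17 M
- summer: partner 0.15 M; run made earlier
- autumn: partner 1 M; run made earlier
- gamma: partner 0.136 M; time 30 min
- eta: partner 0.680 M; time 30 min
- beta: partner 0.255 M; time 30 min

| run | time / min | bis adduct / % | first product / % |
|---|---|---|---|
| summer | 1.33 | 0 | 4.5 |
| summer | 4.00 | 0.7 | 9.8 |
| summer | 8.00 | 2.1 | 16.3 |
| summer | 10.0 | 1.8 | 19.1 |
| summer | 15.0 | 2.8 | 24.5 |
| autumn | 1.33 | 2.0 | 22.5 |
| autumn | 4.00 | 10.6 | 46.0 |
| autumn | 8.00 | 19.9 | 58.1 |
| autumn | 10.0 | 23.1 | 61.0 |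
| autumn | 15.0 | 28.6 | 64.7 |

(scatter of a reading: 0.5 percentage points)

1. which of these holds the largest part of the starting material at the end of gamma (bis adduct / other mono adduct / starting material / first product)
2. which of these holds the largest part of the starting material at the end of eta (bis adduct / other mono adduct / starting material / first product)
3. which of these holds the largest part of the starting material at the end of beta (bis adduct / other mono adduct / starting material / first product)
4. amount of bis adduct at the end of gamma, in percent of the starting material charged



The summer run at 15.0 min holds 24.5 % first product and 2.8 % bis adduct, and the autumn run at 1.33 min holds 22.5 % and 2.0 %. The times differ by a factor of 11.3, yet the two states stand close together. This looks odd until I see that autumn has 6.67 times the partner. If each step takes partner once, partner multiplies every rate alike, so it drops out of the path of bis adduct against first product, and so does the clock. I therefore read the path. Between the first two autumn readings, the gain in bis adduct over the gain in first product is 0.366. I call this the bis slope, a differential selectivity as read. The straight line through those two readings meets zero bis adduct at 17.0 % first product, but that is an intercept of this chord and not the start of the path, since summer at 8.00 min reads 2.1 % bis adduct at 16.3 % first product. So I use the line only between the two autumn readings. Summer's last reading played no part in this line, which gives 2.73 % there against the 2.8 % read, within the scatter of 0.5 percentage points.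

The forecast puts starting material on top in gamma, first product in eta and first product in beta, with 4.5 % bis adduct at the end of gamma. Its ground is that “Early bis is too fast for the route through first product”. It sets gamma's first product at 32%, while my line, read backwards, ties its bis adduct to 29.3 % first product, so its two figures are not quite one point of my line.

Gamma gives 4.10 % bis adduct, and the leaders are starting material, first product and first product, as forecast. At 30.0 min in gamma, the other mono adduct is still made 1.42 times faster than it is used, each step taken net. The bis slope, applied to gamma's 28.3 % first product, gives 4.13 %.

    starting material + partner → first product + by-product (k = 0.220 M⁻¹ min⁻¹)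
    starting material + partner → other mono adduct + by-product (k = 0.0860 M⁻¹ min⁻¹)
    partner + first product → bis adduct + by-product (k = 0.00680 M⁻¹ min⁻¹)
    partner + other mono adduct → bis adduct + by-product (k = 0.400 M⁻¹ min⁻¹)
    starting material + first product → side product (k = 0.0380 M⁻¹ min⁻¹)
    partner ⇌ dormant form (K = 0.680, k = 0.0270 min⁻¹)

The same flask as gamma, read at 80 min, holds 33.3 % first product, for which the bis slope gives 5.95 %. The computed bis adduct there is 7.65 %, 1.7 points above the line.

(All runs were computed with made-up constants; noise was put on by code.)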